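Do not take Z plus Q for all the product: D counts in neither, and free Z drains into it.

all flasks: time 3.0 min
- spring: X 2.0 mM (fed, over 2.5 min); J 1.10 equiv; the addition at 5 °C, then warmed to 25 °C; the feed brings no volume worth counting
- midnight: X 2.0 mM; J 1.10 equiv; everything together at the start at 5 °C, warmed to 25 °C at 2.5 min
- dusk: X 2.0 mM (fed, over 2.5 min); J 1.10 equiv; all else is in the flask from the start; the feed brings no volume worth counting; temperature 25 °C
- autumn: X 2.0 mM (in portions, 5, over 2.5 min); J 1.10 equiv; first portion at the start, last at 2.5 min; temperature 25 °C
- winter: X 2.0 mM; J 1.10 equiv (fed, over 2.5 min); all else is in the flask from the start; the feed brings no volume worth counting; temperature 25 °C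

    X + J → Z + L (k1 = 15 L mol⁻¹ s⁻¹, Ea1 = 44.0 kJ mol⁻¹)
    X + Z ⇌ X.Z, settled at all times (K2 = 470 L mol⁻¹, ΔH2 = −43.0 kJ mol⁻¹)
    Z → Q (k3 = 0.0051 s⁻¹, Ea3 = 91.0 kJ mol⁻¹)
    Z ⇌ D (K4 = 8.0, k4 = 0.027 s⁻¹, Ea4 = 87.0 kJ mol⁻¹, ΔH4 = 14.0 kJ mol⁻¹)
    (constants at 25 °C)

1. which flask leads in share of Z in Z plus Q ("all alike" within 1.5 percentage points) (spring / midnight / dusk / autumn / winter / all alike)
2. share of Z in Z plus Q at the end, spring
3. share of Z in Z plus Q at the end, midnight
4. share of Z in Z plus Q at the end, dusk
5. share of Z in Z plus Q at the end, autumn
6. share of Z in Z plus Q at the end, winter

- a species is counted by the X in it: one X.Z counts as two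
- amounts and yields of Z count X.Z too
- all constants are for 25 °C and move with temperature by the activation energies and enthalpies
- in an amount of Z, one X.Z counts as one Z

Ask first what the end state must be. Free Z and D tend to a balance with c_D/c_Z equal to 8.0, while Q is a one-way exit, so the pair Z and D leaks into Q as time runs.

Then ask how fast this happens. Free Z and D relax towards balance with the constant k4 + k4/K4 = 1.82 min⁻¹ at 25 °C, a half-life of 0.381 min. The forward k4 exceeds k3 by a selectivity factor of 5.29, so free Z leaves mostly towards D at first.

Now fold this into one number. For dusk, autumn and winter, 1.82 min⁻¹ times 3.0 min gives 5.47. Call this product of the relaxation constant and the time spent at 25 °C the warm number. It counts how many relaxation times the free Z has been given.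

For spring and midnight, count the cold part as standing still, a rough step with 87.0 kJ mol⁻¹ on the way to D. The warm time is then 0.500 min and the warm number 0.911, which is smaller than the other. Read off it, spring and midnight have gone about 59.8% of the way through one relaxation when the clock stops, while the flasks held at 25 °C have the larger warm number, 5.47, and a longer time of feeding Q. So expect two groups, with the cold pair well ahead.

Then test whether one number was enough. It was not: the number is equal within each group, and it ignores X.Z and the shape of the feed. It therefore ranks neither spring against midnight nor the three warm flasks among themselves, and it gives no percentages.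

The forecast, made separately, does give them: spring leads, with spring 90% (range 85% to 94%), midnight 86%, dusk 62%, autumn 61% and winter 60%, holding for the warm flasks that “their different addition modes change this only slightly”.

The simulation puts spring first, with spring 89.1%, midnight 86.1%, dusk 64.9%, autumn 64.4% and winter 65.7%, so the forecast for winter stands 5.7 percentage points low. The warm number of spring, smaller than that of dusk, goes with Q at 4.08% in spring and 10.4% in dusk at 3.00 min. Spring left until 30.0 min has a warm number of 50.1 and a share of 6.12%, with D at 36.3% and Z at 3.89%, a ratio of 9.33.

The rate constants come from no measurement; the flask was simulated.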